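**Retrosynthetic overview**

1. Target 15 ⇐ tri-O-benzyl flavone 14 by hydrogenolysis of the 5-O, 7-O and 3'-O benzyl ethers.
2. Key disconnection: the γ-pyranone C ring of 14 is cut at three bonds, C4a–C4, C4–C3 and O1–C2. The C4 carbonyl carbon, lying between C4a of the phloroglucinol A ring and C3, is taken as carbon monoxide; C4a/C8a/O1 come from iodophenol 2; C3/C2 and the whole B ring come from arylacetylene 10. The three components are joined in one Pd-catalysed carbonylative annulation.
3. 10 ⇐ 3 + 4 (Sonogashira); the 3'-oxygen is then placed on the C–H flanked by the 2'- and 4'-methoxy groups by directed ortho-metalation, borylation and oxidation. 2 ⇐ 1 by ortho-iodination.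
4. Ring order: the A and B rings are bought as arenes; the C ring is the only ring formed (step 5).

Key step: step 5

Remark: the target has no stereocentre and no other element of chirality; the SMILES describes one achiral compound, so no stereocontrol is needed.

**Route**

Step 1
Reactants: 1 3,5-bis(benzyloxy)phenol
Product: 2 3,5-bis(benzyloxy)-2-iodophenol
Conditions: NIS (1.0 equiv), CH2Cl2, −20 → 0 °C, dark; chromatography
Reagents that add atoms: N-iodosuccinimide, O=C1CCC(=O)N1I
Why: Electrophilic aromatic iodination of a phloroglucinol-type phenol; the two equivalent positions ortho to the free OH (each para to a benzyloxy group) are statistically favoured and less shielded than C4 between two OBn groups, so the 2-iodide should be the main product, and one equivalent of NIS at low temperature limits di-iodination.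

Step 2
Reactants: 3 1-iodo-2,4,5-trimethoxybenzene; 4 (triisopropylsilyl)acetylene
Product: 5 triisopropyl[(2,4,5-trimethoxyphenyl)ethynyl]silane
Conditions: PdCl2(PPh3)2 (2 mol%), CuI (4 mol%), Et3N/THF, 50 °C
Reagents that add atoms: (triisopropylsilyl)acetylene (compound 4), C#C[Si](C(C)C)(C(C)C)C(C)C
Why: Sonogashira coupling of an aryl iodide with a terminal alkyne; the bulky TIPS group is chosen so that the alkyne survives the organolithium step that follows.

Step 3
Reactants: 5 triisopropyl[(2,4,5-trimethoxyphenyl)ethynyl]silane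
Product: 8 2,3,6-trimethoxy-5-[(triisopropylsilyl)ethynyl]phenol, via aryllithium 6 (not isolated), via dimethyl arylboronate 7 (not isolated)
Conditions: n-BuLi (1.2 equiv), TMEDA, THF, 0 °C; B(OMe)3, −78 °C → rt; then AcOH, 30% aq. H2O2, 0 °C → rt
Reagents that add atoms: n-butyllithium, [Li]CCCC (Li of 6); trimethyl borate, COB(OC)OC (B(OMe)2 of 7); hydrogen peroxide, OO (phenolic O of 8)
Why: Directed ortho-metalation at the C–H flanked by two methoxy groups (the site lithiated in 1,2,4-trimethoxybenzene itself), trapping as boronate 7 and ipso-oxidation of the C–B bond should place the 3'-oxygen; the TIPS-alkyne is inert to n-BuLi and to buffered peroxide.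

Step 4
Reactants: 8 2,3,6-trimethoxy-5-[(triisopropylsilyl)ethynyl]phenol
Product: 10 3-(benzyloxy)-1-ethynyl-2,4,5-trimethoxybenzene, via silylalkyne benzyl ether 9 (not isolated)
Conditions: BnBr (1.2 equiv), K2CO3, DMF, 50 °C; then TBAF (1.5 equiv, THF), rt
Reagents that add atoms: benzyl bromide, BrCc1ccccc1
Why: Williamson O-benzylation of the phenoxide followed in the same flask by fluoride-induced cleavage of the C(sp)–Si bond; both are standard and neither touches the methyl ethers.

Step 5
Reactants: 2 3,5-bis(benzyloxy)-2-iodophenol; 10 3-(benzyloxy)-1-ethynyl-2,4,5-trimethoxybenzene; 11 carbon monoxide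
Product: 14 5,7-bis(benzyloxy)-2-[3-(benzyloxy)-2,4,5-trimethoxyphenyl]-4H-chromen-4-one, via hydroxyaryl ynone 12 (not isolated), via E-enaminone 13 (not isolated)
Conditions: PdCl2(dppf) (5 mol%), CO (20 bar), Et2NH (solvent), 120 °C, autoclave
Reagents that add atoms: carbon monoxide (compound 11), [C-]#[O+]; diethylamine, CCNCC (present in 13 only, released on ring closure)
Why: Oxidative addition of Pd(0) into the C–I bond of 2, CO insertion and copper-free alkynylation with 10 on palladium should give o-hydroxyaryl ynone 12 with release of HI to the amine; Et2NH then adds to the ynone to give β-aminoenone 13, and the neighbouring phenol displaces the amine by intramolecular addition–elimination to form the pyranone. The closest known reaction type is the Pd-catalysed carbonylative annulation of o-iodophenols with terminal arylacetylenes in a secondary amine, which gives flavones in one operation. The C ring closes through O1–C2 bond formation in a 6-endo mode (6-endo-dig with respect to 12, 6-endo-trig addition–elimination on 13), and routing the closure through 13 is what disfavours the 5-exo-dig closure to an aurone. No stereocentre is formed. The step needs CO insertion to precede alkynylation, which the electron-rich, doubly ortho-substituted aryl-palladium from 2 together with 20 bar CO should secure, so that the non-carbonylative path to a 2-arylbenzofuran is suppressed. All other oxygens are capped as benzyl or methyl ethers, so the only nucleophilic OH is the one that closes the ring.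

Step 6
Reactants: 14 5,7-bis(benzyloxy)-2-[3-(benzyloxy)-2,4,5-trimethoxyphenyl]-4H-chromen-4-one
Product: 15 5,7,3'-trihydroxy-2',4',5'-trimethoxyflavone
Conditions: H2 (1 atm), 10% Pd/C, THF/MeOH, rt, stopped after uptake of 3 equiv H2
Reagents that add atoms: none
Why: Catalytic hydrogenolysis cleaves the three aryl benzyl ethers while aryl methyl ethers are inert, and the conjugated C2=C3 bond of a flavone is reduced much more slowly under these mild conditions.

**Compound list**

1 | 3,5-bis(benzyloxy)phenol | Oc1cc(OCc2ccccc2)cc(OCc2ccccc2)c1 | starting material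
2 | 3,5-bis(benzyloxy)-2-iodophenol | Oc1cc(OCc2ccccc2)cc(OCc2ccccc2)c1I | intermediate
3 | 1-iodo-2,4,5-trimethoxybenzene | COc1cc(OC)c(OC)cc1I | starting material
4 | (triisopropylsilyl)acetylene | C#C[Si](C(C)C)(C(C)C)C(C)C | starting material
5 | triisopropyl[(2,4,5-trimethoxyphenyl)ethynyl]silane | COc1cc(OC)c(OC)cc1C#C[Si](C(C)C)(C(C)C)C(C)C | intermediate
6 | {2,3,6-trimethoxy-5-[(triisopropylsilyl)ethynyl]phenyl}lithium | [Li]c1c(OC)c(OC)cc(C#C[Si](C(C)C)(C(C)C)C(C)C)c1OC | intermediate
7 | dimethyl {2,3,6-trimethoxy-5-[(triisopropylsilyl)ethynyl]phenyl}boronate | COB(OC)c1c(OC)c(OC)cc(C#C[Si](C(C)C)(C(C)C)C(C)C)c1OC | intermediate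
8 | 2,3,6-trimethoxy-5-[(triisopropylsilyl)ethynyl]phenol | Oc1c(OC)c(OC)cc(C#C[Si](C(C)C)(C(C)C)C(C)C)c1OC | intermediate
9 | {[3-(benzyloxy)-2,4,5-trimethoxyphenyl]ethynyl}triisopropylsilane | COc1cc(C#C[Si](C(C)C)(C(C)C)C(C)C)c(OC)c(OCc2ccccc2)c1OC | intermediate
10 | 3-(benzyloxy)-1-ethynyl-2,4,5-trimethoxybenzene | COc1cc(C#C)c(OC)c(OCc2ccccc2)c1OC | intermediate
11 | carbon monoxide | [C-]#[O+] | starting material
12 | 1-[2,4-bis(benzyloxy)-6-hydroxyphenyl]-3-[3-(benzyloxy)-2,4,5-trimethoxyphenyl]prop-2-yn-1-one | COc1cc(C#CC(=O)c2c(O)cc(OCc3ccccc3)cc2OCc2ccccc2)c(OC)c(OCc2ccccc2)c1OC | intermediate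
13 | (E)-1-[2,4-bis(benzyloxy)-6-hydroxyphenyl]-3-[3-(benzyloxy)-2,4,5-trimethoxyphenyl]-3-(diethylamino)prop-2-en-1-one | CCN(CC)/C(=C/C(=O)c1c(O)cc(OCc2ccccc2)cc1OCc1ccccc1)c1cc(OC)c(OC)c(OCc2ccccc2)c1OC | intermediate
14 | 5,7-bis(benzyloxy)-2-[3-(benzyloxy)-2,4,5-trimethoxyphenyl]-4H-chromen-4-one | COc1cc(-c2cc(=O)c3c(OCc4ccccc4)cc(OCc4ccccc4)cc3o2)c(OC)c(OCc2ccccc2)c1OC | intermediate
15 | 5,7,3'-trihydroxy-2',4',5'-trimethoxyflavone | COc1cc(-c2cc(=O)c3c(O)cc(O)cc3o2)c(OC)c(O)c1OC | target

**Step count**

Total steps: 6. Longest linear sequence: 5 steps (steps 2, 3, 4, 5, 6, starting from 3).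

**Steps most likely to fail, with fallbacks**

Step 5 (key step). What may go wrong: alkynylation of the aryl-palladium before CO insertion and subsequent cyclisation to a benzofuran; 5-exo closure to the aurone; capture of the acyl-palladium by diethylamine; protodeiodination of the electron-rich iodide. Fallback, CO-free and with the C4a–C4 bond made by organolithium acylation; it sets out from 10 and 2 and comes back to the route at 12 (now isolated) and then 14. Alkyne 10 is deprotonated with n-BuLi (THF, −78 °C) to lithium [3-(benzyloxy)-2,4,5-trimethoxyphenyl]acetylide F1, which is acylated with N-methoxy-N-methylcarbamoyl chloride to give 3-[3-(benzyloxy)-2,4,5-trimethoxyphenyl]-N-methoxy-N-methylprop-2-ynamide F2. Iodophenol 2 is treated with n-BuLi (2.1 equiv, THF, −78 °C; O–H deprotonation, then I/Li exchange) to give lithium 3,5-bis(benzyloxy)-2-lithiophenoxide F3, which should add to F2 and, after mild acidic work-up, deliver ynone 12. Warming 12 in Et2NH/EtOH should close the ring through 13 to 14, as in the second half of step 5.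

Step 1. What may go wrong: iodination para to the free hydroxyl (between the two benzyloxy groups) and over-iodination, giving a mixture that is hard to separate. Fallback, in which the phenolic oxygen is deactivated so that attack is steered para to a benzyloxy group; it sets out from 1 and comes back at 2. Acetylation of 1 (Ac2O, pyridine) should give 3,5-bis(benzyloxy)phenyl acetate F4. Iodination (NIS, cat. TFA, MeCN, rt) should then occur ortho to the acetoxy group and para to OBn, as is usual for 5-substituted 1,3-dialkoxybenzenes, to give 3,5-bis(benzyloxy)-2-iodophenyl acetate F5. Methanolysis (K2CO3, MeOH, rt) returns 2.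

Step 3. What may go wrong: lithiation next to the alkyne (C6) instead of between the methoxy groups, attack of butyllithium on the silylalkyne, or over-oxidation of the electron-rich phenol by peroxide. Fallback, in which the oxygen is installed on the parent arene before the alkyne is attached; it sets out from 4 and from commercial 1,2,4-trimethoxybenzene F6 (the parent arene of 3) and comes back at 8. Lithiation of F6 (n-BuLi, TMEDA, THF, 0 °C) gives (2,3,6-trimethoxyphenyl)lithium F7, which is trapped with B(OMe)3 as dimethyl (2,3,6-trimethoxyphenyl)boronate F8 and oxidised (H2O2, AcOH) to 2,3,6-trimethoxyphenol F9. Acetylation (Ac2O, pyridine) gives 2,3,6-trimethoxyphenyl acetate F10. Iodination (NIS, cat. TFA, MeCN) should go para to the 2-methoxy group rather than para to the deactivating acetoxy group, giving 3-iodo-2,5,6-trimethoxyphenyl acetate F11. Sonogashira coupling of F11 with 4 (PdCl2(PPh3)2, CuI, Et3N) gives 2,3,6-trimethoxy-5-[(triisopropylsilyl)ethynyl]phenyl acetate F12, and methanolysis (K2CO3, MeOH) gives 8.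

**Further compounds**

F1 | step 5 | lithium [3-(benzyloxy)-2,4,5-trimethoxyphenyl]acetylide | [Li]C#Cc1cc(OC)c(OC)c(OCc2ccccc2)c1OC
F2 | step 5 | 3-[3-(benzyloxy)-2,4,5-trimethoxyphenyl]-N-methoxy-N-methylprop-2-ynamide | CON(C)C(=O)C#Cc1cc(OC)c(OC)c(OCc2ccccc2)c1OC
F3 | step 5 | lithium 3,5-bis(benzyloxy)-2-lithiophenoxide | [Li]Oc1cc(OCc2ccccc2)cc(OCc2ccccc2)c1[Li]
F4 | step 1 | 3,5-bis(benzyloxy)phenyl acetate | CC(=O)Oc1cc(OCc2ccccc2)cc(OCc2ccccc2)c1
F5 | step 1 | 3,5-bis(benzyloxy)-2-iodophenyl acetate | CC(=O)Oc1cc(OCc2ccccc2)cc(OCc2ccccc2)c1I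
F6 | step 3 | 1,2,4-trimethoxybenzene | COc1ccc(OC)c(OC)c1
F7 | step 3 | (2,3,6-trimethoxyphenyl)lithium | [Li]c1c(OC)ccc(OC)c1OC
F8 | step 3 | dimethyl (2,3,6-trimethoxyphenyl)boronate | COB(OC)c1c(OC)ccc(OC)c1OC
F9 | step 3 | 2,3,6-trimethoxyphenol | Oc1c(OC)ccc(OC)c1OC
F10 | step 3 | 2,3,6-trimethoxyphenyl acetate | CC(=O)Oc1c(OC)ccc(OC)c1OC
F11 | step 3 | 3-iodo-2,5,6-trimethoxyphenyl acetate | CC(=O)Oc1c(OC)c(I)cc(OC)c1OC
F12 | step 3 | 2,3,6-trimethoxy-5-[(triisopropylsilyl)ethynyl]phenyl acetate | CC(=O)Oc1c(OC)c(C#C[Si](C(C)C)(C(C)C)C(C)C)cc(OC)c1OC
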